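## Structural features

Atom labels follow elemanolide numbering: ring A is the cyclohexane C5–C10, ring B the γ-lactone O6–C12–C11–C7–C6, C1=C2 the vinyl group on C10, and C3/C4/C15 the isopropenyl group on C5.

- The target is a cyclohexane (ring A) with a γ-lactone (ring B) cis-fused across C6–C7.
- Five ring stereocentres stand in a row (C10, C5, C6, C7, C8; only C9 is a methylene), and the fully substituted carbinol carbon C11 of ring B adjoins C7, so six stereocentres form one block.
- C10 is an all-carbon quaternary centre (methyl, vinyl) next to the C5 methine. Methyl, isopropenyl and the C8 acetate lie on one face; vinyl, the C6 oxygen and the C7–C11 bond lie on the other.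
- Fragile groups are the angelate (Z to E drift under base, nucleophiles or heat), the tertiary α-acyloxy lactone, and the 1,3-related oxygens O6 and O8. Both oxygens are γ to C12, so a free O8 hydroxyl can compete with O6 for C12.
- Three unconjugated alkenes, two of them terminal, rule out hydrogenation, ozonolysis and most electrophilic reagents late in the route.
- The real difficulty is the quaternary centre C10 of defined configuration beside C5, in a ring that also needs three oxygenated carbons.
- The key step exploits the fact that C10 carries a methyl group and a one-carbon stub (C1) that can be a formyl group, and that its neighbour C9 is a plain methylene joined through C8 to a former alkene. This is the retron of a 1,2-shift of C9 from C1 to C10, so ring A can come from the seven-membered ring C10–C1–C9–C8–C7–C6–C5 by contraction.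

## Logic of the disconnections

**27 ⇒ 26 ⇒ 25 ⇒ 22 + 23.** The two ester C–O bonds (O8–acetyl, O11–angeloyl) are cut first because they are the most labile groups. O8 stays silylated while the hindered O11 is acylated, so no free hydroxyl can accept or pass on the angeloyl group, and the simple acetylation comes last. The gain is a stable hydroxy lactone. The forward steps must acylate a tertiary alcohol without Z to E isomerisation and then remove silicon without touching the angelate.

**22 ⇒ 20.** The C11–O bond is cut. A tertiary carbinol next to a carbonyl is the retron of an enolate oxidation, and the cut makes the C11 configuration of the precursor irrelevant. The forward step needs the oxidant to attack the convex face of the cis-fused enolate and needs C11–H to be the only acidic site, which is why O8 carries silicon and not an acetyl group.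

**20 ⇒ 19 ⇒ 18.** C12 is taken back to the acetal oxidation level and the O8 silyl group is removed. The lactol ether is what a radical closure delivers. O8 must be capped before C12 becomes an acyl carbon, or the lactol could re-close on O8. The forward oxidation has to spare a secondary silyl ether and three alkenes.

**18 ⇒ 16.** C7–C11 and C8–O are cut. The O6 tether enforces the cis ring fusion, and one step makes ring B and two stereocentres from an alkene. The gain is a monocyclic cyclohexenyl bromoacetal. The forward step needs 5-exo closure to outrun capture of the first radical by O2, and needs O2 to approach C8 anti to the new ring.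

**16 ⇒ 15 ⇒ 13.** The O6–acetal bond is cut, O6 is returned to its silyl ether, and C1=C2 is cut back to the formyl group. This exposes the aldehyde needed for the key retron. The forward methylenation of a neopentyl, non-enolisable aldehyde is undemanding.

**13 ⇒ 12.** This is the key cut. C9–C10 is broken, C9 is reattached to C1, and C1 and C10 are bridged by oxygen. The quaternary stereocentre disappears into an epoxide whose face can be set by C5. The forward step must ionise at C10, shift C9 rather than hydrogen, and proceed with inversion.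

**12 ⇒ 11 ⇒ 10.** The epoxide C–O bonds are removed and the C10=C1 alkene is cut by retro-metathesis. C5 then carries two identical isopropenyl groups and stops being a stereocentre, so only C6 is left. The forward steps need the peracid to pick the trisubstituted alkene and the face anti to isopropenyl, and need the metathesis to choose between two diastereotopic isopropenyl groups.

**10 ⇒ 9 ⇒ 8 ⇒ 4 + 5.** Silicon is removed, the Z-alkene C7=C8 is taken back to an alkyne, and C5–C6 is cut. A carbinol flanked by a bis(isopropenyl)methyl group is the γ-adduct of a pentadienyl metal and an aldehyde, so the one remaining stereocentre can be set by a chiral reagent. The forward steps need γ-regioselectivity, enantioface control, and a semihydrogenation that stops at the Z-alkene.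

**4 ⇒ 3 ⇒ 1 + 2.** The sp–sp3 bond C8–C9 is cut and the oxidation level adjusted. The forward steps need C-allylation (not O-allylation) and an oxidation that does not isomerise the skipped enyne.

## Other disconnections considered

**Alternative 1:** The cut is at C8–C9 and C10–C1.
- *Forward step.* The selenoester A1 has twin isopropenyl groups on C5 and a dimethyl(vinyl)silyl ether on O6. Under radical chain conditions its C8 acyl radical would close 6-endo on the CH2 end of one isopropenyl group. The tertiary C10 radical would then add to the silicon-bearing vinyl carbon through a six-membered transition state and expel the silyl radical. Hydrolysis would give the hydroxy ketone A2.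
- *In its favour.* Ring A, the quaternary centre and its vinyl group arise in one step. The vinyl group is delivered from the O6 face by a tether, and no methylenation is needed.
- *Against it here.* The choice between the isopropenyl groups is made in an early radical transition state. The tertiary radical must attack the more substituted vinylsilane carbon in competition with hydrogen transfer. A2 is a β-hydroxy ketone prone to dehydration. A2 also lacks the C7=C8 alkene, so ring B would need alkylation α to C8 next to a β-leaving group and a face-selective reduction at C8.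
- *Comparison.* On step count to ring A and on how the vinyl group arrives, this plan is the better one. On the desymmetrisation idea the two are equal. On mechanism it stacks two radical events of uncertain selectivity where the chosen plan has one stereospecific ionic shift. On the lactone annulation it is weaker.

**Alternative 2:** The cut is at C7–C11 and C8–O.
- *Forward step.* The bromoacetal A3 (identical with 16) would give, under Bu3SnH and air, a C11 radical that closes 5-exo on C7. The C8 radical would take up O2, giving the hydroxylated lactol ether A4 (identical with 18).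
- *In its favour.* Ring B and two stereocentres come in one step, the tether guarantees the cis fusion, and the oxygen enters C8 anti to the new ring.
- *Against it here.* As a strategic centre it presupposes ring A with C10, C5 and C6 already set, so it leaves the hardest problem open. Capture of the first radical by O2 competes with closure, and C11 and the acetal carbon form without control.
- *Comparison.* In stereocentres made per step it is the equal or the better of the chosen key step (two against one). In mechanistic risk it is comparable. It is not a rival, because it concerns ring B and the chosen plan already uses it as step 11.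

**Alternative 3:** The cut is at C6–C7 and O6–C12.
- *Forward step.* The acyclic aldehyde A5 carries a (Z)-2-(bromomethyl)enoate. Zinc dust, or CrCl2 (divalent chromium), would give an allylmetal whose γ-carbon C7 adds to the C6 aldehyde, and the alkoxide would lactonise to the cis-fused α-methylene lactone A6.
- *In its favour.* Both rings close in one step and the C8 oxygen is present and protected from the start. The exocyclic methylene could become the C11 carbinol by a radical hydration, which would shorten the endgame.
- *Against it here.* A5 must already hold C5, C8 and the quaternary C10 in an open chain, so the central problem moves into acyclic stereocontrol. C5 in A5 is both α to the aldehyde and allylic, and would epimerise or conjugate easily. The C6/C7 outcome rests on Felkin-type induction beside a quaternary carbon. Hydration of the methylene would have to be selective among four alkenes.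
- *Comparison.* On convergence and endgame length it is the better plan. On ring formation per step it is at least equal. On access to its precursor and on stereochemical security at C10 and C5 the chosen plan is stronger.

Key step: step 8

Assumption: the borane 7 built from (−)-Ipc2BOMe (from (+)-α-pinene) is taken to attack the Si face of 4, as the parent allyl reagent does with simple aldehydes; the antipodal reagent would be used otherwise.

Design note on the precursor: O6 is kept as a tert-butyldimethylsilyl ether from 10 to 13. Its bulk should favour the trans ring closure in step 6, it deactivates C7=C8 toward the peracid in step 7, and silyl ethers are tolerated by the aluminium reagent of step 8. The epoxide oxygen of 12 must lie on the face of the silyloxy group, anti to isopropenyl, and the structures below are consistent with inversion at C10.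

## Route

Step 1
Reactants: 1 propargyl alcohol (prop-2-yn-1-ol); 2 allyl bromide (3-bromoprop-1-ene)
Product: 3 hex-5-en-2-yn-1-ol
Conditions: CuI (copper iodide, 10 mol %), K2CO3, Bu4NBr (cat.), DMF, rt
Reagents that add atoms: none
Why: Copper-catalysed coupling of a terminal alkyne with an allylic halide; the copper acetylide formed under carbonate substitutes allyl bromide at carbon, and the hydroxyl group, which carbonate does not deprotonate, is not allylated.

Step 2
Reactants: 3 hex-5-en-2-yn-1-ol
Product: 4 hex-5-en-2-ynal
Conditions: Dess–Martin periodinane, CH2Cl2, 0 °C → rt; kept as a cold solution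
Reagents that add atoms: none
Why: Dess–Martin oxidation of a primary propargylic alcohol stops at the aldehyde under non-basic conditions, which matters because the doubly activated methylene of the skipped enynal isomerises with base; the volatile aldehyde is not taken to dryness.

Step 3
Reactants: 4 hex-5-en-2-ynal; 5 2,4-dimethylpenta-1,3-diene
Product: 8 (4S)-2-methyl-3-(prop-1-en-2-yl)nona-1,8-dien-5-yn-4-ol, via potassium 2,4-dimethylpentadienide 6 (not isolated), via (2,4-dimethylpenta-2,4-dienyl)diisopinocampheylborane 7 (not isolated)
Conditions: 5, n-BuLi, KOtBu, THF, −78 → −45 °C; (−)-Ipc2BOMe, −78 °C; BF3·OEt2; 4, −78 °C; NaOH, H2O2, 0 °C → rt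
Reagents that add atoms: none
Why: Brown-type asymmetric allylboration used as a γ-pentadienylboration; the primary borane 7 reacts through a chair six-membered transition state at the central carbon of the pentadienyl unit, so both isopropenyl groups end on C5 and C6 is the only new stereocentre. The isopinocampheyl groups direct attack to the Si face of the aldehyde, which gives the S carbinol.

Step 4
Reactants: 8 (4S)-2-methyl-3-(prop-1-en-2-yl)nona-1,8-dien-5-yn-4-ol
Product: 9 (4R,5Z)-2-methyl-3-(prop-1-en-2-yl)nona-1,5,8-trien-4-ol
Conditions: H2 (1 atm), Pd/CaCO3 poisoned with Pb(OAc)2, quinoline, EtOAc, rt, stopped after 1 equiv H2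
Reagents that add atoms: none
Why: Lindlar semihydrogenation; syn addition of hydrogen on the poisoned palladium surface gives the Z alkene C7=C8, and the alkyne binds much more strongly than the three alkenes, so uptake can be stopped after one equivalent. The change of descriptor at C6 from S to R is a priority effect only.

Step 5
Reactants: 9 (4R,5Z)-2-methyl-3-(prop-1-en-2-yl)nona-1,5,8-trien-4-ol
Product: 10 tert-butyl(dimethyl){[(4R,5Z)-2-methyl-3-(prop-1-en-2-yl)nona-1,5,8-trien-4-yl]oxy}silane
Conditions: TBSOTf, 2,6-lutidine, CH2Cl2, −78 → 0 °C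
Reagents that add atoms: tert-butyldimethylsilyl trifluoromethanesulfonate, CC(C)(C)[Si](C)(C)OS(=O)(=O)C(F)(F)F
Why: Silylation of a hindered secondary alcohol with the silyl triflate and a non-nucleophilic base; no stereocentre is touched.

Step 6
Reactants: 10 tert-butyl(dimethyl){[(4R,5Z)-2-methyl-3-(prop-1-en-2-yl)nona-1,5,8-trien-4-yl]oxy}silane
Product: 11 tert-butyl(dimethyl){[(1R,7R)-6-methyl-7-(prop-1-en-2-yl)cyclohepta-2,5-dien-1-yl]oxy}silane
Conditions: second-generation Grubbs catalyst (5 mol %), CH2Cl2 (5 mM), 40 °C
Reagents that add atoms: none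
Why: Ring-closing olefin metathesis; the ruthenium carbene forms at the monosubstituted C1 vinyl group and closes on the CH2 of one isopropenyl group, with the Z alkene C7=C8 holding the chain in a shape suited to a seven-membered ring. The isopropenyl group that reacts should be the one that leaves its twin pseudo-equatorial and trans to the bulky silyloxy group, which sets C5 under control by C6.

Step 7
Reactants: 11 tert-butyl(dimethyl){[(1R,7R)-6-methyl-7-(prop-1-en-2-yl)cyclohepta-2,5-dien-1-yl]oxy}silane
Product: 12 tert-butyl(dimethyl){[(1R,2S,3R,7S)-1-methyl-2-(prop-1-en-2-yl)-8-oxabicyclo[5.1.0]oct-4-en-3-yl]oxy}silane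
Conditions: mCPBA (1.05 equiv), NaHCO3, CH2Cl2, −20 → 0 °C
Reagents that add atoms: 3-chloroperoxybenzoic acid, OOC(=O)c1cccc(Cl)c1
Why: Prilezhaev epoxidation; the trisubstituted C10=C1 alkene is the most electron-rich of the four (isopropenyl is 1,1-disubstituted, C7=C8 is deactivated by the allylic silyloxy group). The peracid should approach anti to the isopropenyl group on the adjacent allylic carbon C5, placing oxygen on the face of the silyloxy group, and bicarbonate keeps the acid-labile epoxide from rearranging early.

Step 8
Reactants: 12 tert-butyl(dimethyl){[(1R,2S,3R,7S)-1-methyl-2-(prop-1-en-2-yl)-8-oxabicyclo[5.1.0]oct-4-en-3-yl]oxy}silane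
Product: 13 (1S,5R,6R)-5-{[tert-butyl(dimethyl)silyl]oxy}-1-methyl-6-(prop-1-en-2-yl)cyclohex-3-ene-1-carbaldehyde
Conditions: MeAl(OAr)2 (Ar = 4-bromo-2,6-di-tert-butylphenyl; from Me3Al and ArOH, 2 equiv), CH2Cl2, −78 → −40 °C; H2O quench
Reagents that add atoms: none
Why: The hindered aluminium Lewis acid binds the epoxide oxygen and the bond from oxygen to the tertiary carbon C10 ionises; as charge builds at C10 the C1–C9 bond shifts to C10 on the face opposite the departing oxygen, and C1, which keeps the oxygen, becomes the formyl carbon. The closest known reaction type is the Meinwald (semipinacol) rearrangement of 1-methylcycloalkene oxides to ring-contracted 1-methylcycloalkanecarbaldehydes, and of trisubstituted epoxides to aldehydes with this aluminium aryloxide. Ring A is closed not by a cyclisation but by this 1,2-alkyl shift, a contraction of the seven-membered carbocycle to the six-membered one in which C9–C10 replaces C9–C1. The one new stereocentre, C10, forms with inversion relative to the epoxide, whose face was fixed in step 7 by the C5 isopropenyl group, so the formyl group ends on the former oxygen face (trans to isopropenyl, cis to silyloxy) and the methyl group cis to isopropenyl. Three selectivities are needed: ionisation at C10 and not C1 (tertiary against secondary carbon); migration of C9 and not of the C1 hydrogen (C9 is allylic, and the bulky aryloxide ligands are expected to turn the O–Al group outward so that the ring bond lies anti to the breaking C–O bond); and no capture of the cation by the isopropenyl or C7=C8 π bonds or by proton loss (concerted shift, low temperature, non-basic medium). The silyl ether is a spectator of a kind this reagent tolerates, and the product cannot epimerise because C10 bears no hydrogen. The aldehyde is used at once in step 9 so that a Lewis-acid-induced ene reaction with the neighbouring isopropenyl group has no time to occur.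

Step 9
Reactants: 13 (1S,5R,6R)-5-{[tert-butyl(dimethyl)silyl]oxy}-1-methyl-6-(prop-1-en-2-yl)cyclohex-3-ene-1-carbaldehyde
Product: 15 (1R,5R,6R)-5-ethenyl-5-methyl-6-(prop-1-en-2-yl)cyclohex-2-en-1-ol, via O6-silylated triene 14 (not isolated)
Conditions: Ph3PCH3Br, KOtBu, THF, 0 °C → rt; then Bu4NF, THF, rt → 45 °C
Reagents that add atoms: methyltriphenylphosphonium bromide, C[P+](c1ccccc1)(c1ccccc1)c1ccccc1.[Br-]
Why: Wittig methylenation of a neopentyl aldehyde that has no α-hydrogen and so cannot enolise or epimerise, followed in the same flask by fluoride cleavage of the silyl ether; no stereocentre is affected.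

Step 10
Reactants: 15 (1R,5R,6R)-5-ethenyl-5-methyl-6-(prop-1-en-2-yl)cyclohex-2-en-1-ol
Product: 16 (3R,4R,5R)-3-(2-bromo-1-ethoxypropoxy)-5-ethenyl-5-methyl-4-(prop-1-en-2-yl)cyclohex-1-ene (mixture at the acetal and CHBr carbons)
Conditions: ethyl prop-1-enyl ether (excess), NBS, CH2Cl2, −40 → 0 °C
Reagents that add atoms: ethyl prop-1-enyl ether, CC=COCC; N-bromosuccinimide, O=C1CCC(=O)N1Br
Why: Haloacetalisation, the first stage of a Ueno–Stork sequence; the enol ether is far more nucleophilic than the other alkenes toward NBS, and the alcohol traps the resulting oxocarbenium ion. The two new centres are uncontrolled and are both erased later.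

Step 11
Reactants: 16 (3R,4R,5R)-3-(2-bromo-1-ethoxypropoxy)-5-ethenyl-5-methyl-4-(prop-1-en-2-yl)cyclohex-1-ene
Product: 18 (3aR,4S,6R,7R,7aS)-2-ethoxy-6-ethenyl-3,6-dimethyl-7-(prop-1-en-2-yl)octahydro-1-benzofuran-4-ol, via C8 hydroperoxide 17 (not isolated)
Conditions: Bu3SnH (slow addition), Et3B (cat.), dry air (slow stream), toluene, 0 °C → rt; then PPh3
Reagents that add atoms: dioxygen, O=O
Why: Ueno–Stork radical cyclisation with aerobic trapping; the C11 radical closes 5-exo on C7 from the face of the O6 tether, which forces the cis ring fusion and sets C7. The C8 radical should take up O2 on the convex face, anti to the new C7–C11 bond, setting C8, and phosphine reduces the hydroperoxide to the alcohol.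

Step 12
Reactants: 18 (3aR,4S,6R,7R,7aS)-2-ethoxy-6-ethenyl-3,6-dimethyl-7-(prop-1-en-2-yl)octahydro-1-benzofuran-4-ol
Product: 19 tert-butyl{[(3aS,4S,6R,7R,7aS)-2-ethoxy-6-ethenyl-3,6-dimethyl-7-(prop-1-en-2-yl)octahydro-1-benzofuran-4-yl]oxy}dimethylsilane
Conditions: TBSCl, imidazole, DMAP (cat.), DMF, 40 °C
Reagents that add atoms: tert-butyldimethylsilyl chloride, CC(C)(C)[Si](C)(C)Cl
Why: Silylation under mild base that leaves the mixed acetal intact. O8 is capped before C12 becomes a carbonyl so that it cannot compete with O6 for C12, and with silicon rather than acetyl so that step 14 meets no second enolisable ester and no acyl group within reach of the C11 enolate.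

Step 13
Reactants: 19 tert-butyl{[(3aS,4S,6R,7R,7aS)-2-ethoxy-6-ethenyl-3,6-dimethyl-7-(prop-1-en-2-yl)octahydro-1-benzofuran-4-yl]oxy}dimethylsilane
Product: 20 (3aS,4S,6R,7R,7aS)-4-{[tert-butyl(dimethyl)silyl]oxy}-6-ethenyl-3,6-dimethyl-7-(prop-1-en-2-yl)hexahydro-1-benzofuran-2(3H)-one (C3 epimers)
Conditions: CrO3, H2SO4, H2O, acetone, 0 °C, short reaction time
Reagents that add atoms: water, O
Why: Jones oxidation of a lactol ether; acid opens the acetal to the lactol, which chromic acid oxidises to the γ-lactone, and all acetal and C11 isomers converge. A hindered secondary silyl ether and isolated alkenes should survive brief exposure at 0 °C.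

Step 14
Reactants: 20 (3aS,4S,6R,7R,7aS)-4-{[tert-butyl(dimethyl)silyl]oxy}-6-ethenyl-3,6-dimethyl-7-(prop-1-en-2-yl)hexahydro-1-benzofuran-2(3H)-one
Product: 22 (3S,3aS,4S,6R,7R,7aS)-4-{[tert-butyl(dimethyl)silyl]oxy}-6-ethenyl-3-hydroxy-3,6-dimethyl-7-(prop-1-en-2-yl)hexahydro-1-benzofuran-2(3H)-one, via potassium enolate 21 (not isolated)
Conditions: KN(SiMe3)2, THF, −78 °C; 2-(phenylsulfonyl)-3-phenyloxaziridine, −78 °C; AcOH
Reagents that add atoms: 2-(phenylsulfonyl)-3-phenyloxaziridine, O=S(=O)(N1OC1c1ccccc1)c1ccccc1
Why: Davis hydroxylation of a lactone enolate; C11–H is the only acidic site, the enolate erases the C11 mixture, and the oxaziridine should attack the convex face of the cis-fused bicycle, syn to H7 and away from ring A, which sets C11.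

Step 15
Reactants: 22 (3S,3aS,4S,6R,7R,7aS)-4-{[tert-butyl(dimethyl)silyl]oxy}-6-ethenyl-3-hydroxy-3,6-dimethyl-7-(prop-1-en-2-yl)hexahydro-1-benzofuran-2(3H)-one; 23 angelic acid
Product: 25 (3S,3aS,4S,6R,7R,7aS)-4-{[tert-butyl(dimethyl)silyl]oxy}-6-ethenyl-3,6-dimethyl-2-oxo-7-(prop-1-en-2-yl)octahydro-1-benzofuran-3-yl (2Z)-2-methylbut-2-enoate, via angelic 2,4,6-trichlorobenzoic anhydride 24 (not isolated)
Conditions: 23, 2,4,6-trichlorobenzoyl chloride, Et3N, toluene, rt; then 22, DMAP (cat.), toluene, 80 °C
Reagents that add atoms: none
Why: Yamaguchi esterification; the mixed anhydride acylates hindered alcohols at its less hindered angeloyl carbonyl without passing through a free acyl chloride, the pathway by which angelates usually drift to tiglates. C11 is quaternary and cannot epimerise.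

Step 16
Reactants: 25 (3S,3aS,4S,6R,7R,7aS)-4-{[tert-butyl(dimethyl)silyl]oxy}-6-ethenyl-3,6-dimethyl-2-oxo-7-(prop-1-en-2-yl)octahydro-1-benzofuran-3-yl (2Z)-2-methylbut-2-enoate
Product: 26 (3S,3aR,4S,6R,7R,7aS)-6-ethenyl-4-hydroxy-3,6-dimethyl-2-oxo-7-(prop-1-en-2-yl)octahydro-1-benzofuran-3-yl (2Z)-2-methylbut-2-enoate
Conditions: HF·pyridine, pyridine, THF, 0 °C → rt
Reagents that add atoms: none
Why: Fluoride-mediated desilylation under buffered, weakly acidic conditions that open neither the lactone nor the angelate and give no alkoxide that could move an acyl group.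

Step 17
Reactants: 26 (3S,3aR,4S,6R,7R,7aS)-6-ethenyl-4-hydroxy-3,6-dimethyl-2-oxo-7-(prop-1-en-2-yl)octahydro-1-benzofuran-3-yl (2Z)-2-methylbut-2-enoate
Product: 27 (3S,3aR,4S,6R,7R,7aS)-4-acetoxy-6-ethenyl-3,6-dimethyl-2-oxo-7-(prop-1-en-2-yl)octahydro-1-benzofuran-3-yl (2Z)-2-methylbut-2-enoate
Conditions: Ac2O, DMAP (cat.), pyridine, CH2Cl2, 0 °C → rt
Reagents that add atoms: acetic anhydride, CC(=O)OC(C)=O
Why: DMAP-catalysed acetylation of the secondary C8 hydroxyl; it is fast at room temperature, so neither translactonisation to O8 nor isomerisation of the angelate should compete.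

## Compound list

1 | propargyl alcohol (prop-2-yn-1-ol) | C#CCO | starting material
2 | allyl bromide (3-bromoprop-1-ene) | C=CCBr | starting material
3 | hex-5-en-2-yn-1-ol | C=CCC#CCO | intermediate
4 | hex-5-en-2-ynal | C=CCC#CC=O | intermediate
5 | 2,4-dimethylpenta-1,3-diene | CC(C)=CC(C)=C | starting material
6 | potassium 2,4-dimethylpentadienide | [K+].[CH2-]C(C)=CC(C)=C | intermediate
7 | (2,4-dimethylpenta-2,4-dien-1-yl)di[(−)-isopinocampheyl]borane (isopinocampheyl groups from (+)-α-pinene) | C=C(C)C=C(C)CB([C@@H]1C[C@@H]2C[C@H]([C@H]1C)C2(C)C)[C@@H]1C[C@@H]2C[C@H]([C@H]1C)C2(C)C | intermediate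
8 | (4S)-2-methyl-3-(prop-1-en-2-yl)nona-1,8-dien-5-yn-4-ol | C=CCC#C[C@@H](O)C(C(C)=C)C(C)=C | intermediate
9 | (4R,5Z)-2-methyl-3-(prop-1-en-2-yl)nona-1,5,8-trien-4-ol | C=CC/C=C\[C@@H](O)C(C(C)=C)C(C)=C | intermediate
10 | tert-butyl(dimethyl){[(4R,5Z)-2-methyl-3-(prop-1-en-2-yl)nona-1,5,8-trien-4-yl]oxy}silane | C=CC/C=C\[C@@H](O[Si](C)(C)C(C)(C)C)C(C(C)=C)C(C)=C | intermediate
11 | tert-butyl(dimethyl){[(1R,7R)-6-methyl-7-(prop-1-en-2-yl)cyclohepta-2,5-dien-1-yl]oxy}silane (silyloxy and isopropenyl trans) | CC1=CCC=C[C@@H](O[Si](C)(C)C(C)(C)C)[C@@H]1C(=C)C | intermediate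
12 | tert-butyl(dimethyl){[(1R,2S,3R,7S)-1-methyl-2-(prop-1-en-2-yl)-8-oxabicyclo[5.1.0]oct-4-en-3-yl]oxy}silane (epoxide oxygen anti to isopropenyl) | C[C@]12O[C@H]1CC=C[C@@H](O[Si](C)(C)C(C)(C)C)[C@@H]2C(=C)C | intermediate
13 | (1S,5R,6R)-5-{[tert-butyl(dimethyl)silyl]oxy}-1-methyl-6-(prop-1-en-2-yl)cyclohex-3-ene-1-carbaldehyde (formyl trans to isopropenyl) | O=C[C@@]1(C)CC=C[C@@H](O[Si](C)(C)C(C)(C)C)[C@@H]1C(=C)C | intermediate
14 | tert-butyl{[(1R,5R,6R)-5-ethenyl-5-methyl-6-(prop-1-en-2-yl)cyclohex-2-en-1-yl]oxy}dimethylsilane | C=C[C@@]1(C)CC=C[C@@H](O[Si](C)(C)C(C)(C)C)[C@@H]1C(=C)C | intermediate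
15 | (1R,5R,6R)-5-ethenyl-5-methyl-6-(prop-1-en-2-yl)cyclohex-2-en-1-ol | C=C[C@@]1(C)CC=C[C@@H](O)[C@@H]1C(=C)C | intermediate
16 | (3R,4R,5R)-3-(2-bromo-1-ethoxypropoxy)-5-ethenyl-5-methyl-4-(prop-1-en-2-yl)cyclohex-1-ene (mixture at the acetal and CHBr carbons) | C=C[C@@]1(C)CC=C[C@@H](OC(OCC)C(C)Br)[C@@H]1C(=C)C | intermediate
17 | (3aS,4S,6R,7R,7aS)-2-ethoxy-6-ethenyl-4-hydroperoxy-3,6-dimethyl-7-(prop-1-en-2-yl)octahydro-1-benzofuran (epimers at C2 and C3) | C=C[C@@]1(C)C[C@H](OO)[C@@H]2[C@@H](OC(OCC)C2C)[C@@H]1C(=C)C | intermediate
18 | (3aR,4S,6R,7R,7aS)-2-ethoxy-6-ethenyl-3,6-dimethyl-7-(prop-1-en-2-yl)octahydro-1-benzofuran-4-ol (cis-fused, epimers at C2 and C3) | C=C[C@@]1(C)C[C@H](O)[C@@H]2[C@@H](OC(OCC)C2C)[C@@H]1C(=C)C | intermediate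
19 | tert-butyl{[(3aS,4S,6R,7R,7aS)-2-ethoxy-6-ethenyl-3,6-dimethyl-7-(prop-1-en-2-yl)octahydro-1-benzofuran-4-yl]oxy}dimethylsilane (epimers at C2 and C3) | C=C[C@@]1(C)C[C@H](O[Si](C)(C)C(C)(C)C)[C@@H]2[C@@H](OC(OCC)C2C)[C@@H]1C(=C)C | intermediate
20 | (3aS,4S,6R,7R,7aS)-4-{[tert-butyl(dimethyl)silyl]oxy}-6-ethenyl-3,6-dimethyl-7-(prop-1-en-2-yl)hexahydro-1-benzofuran-2(3H)-one (epimers at C3) | C=C[C@@]1(C)C[C@H](O[Si](C)(C)C(C)(C)C)[C@@H]2[C@@H](OC(=O)C2C)[C@@H]1C(=C)C | intermediate
21 | potassium (3aS,4S,6R,7R,7aS)-4-{[tert-butyl(dimethyl)silyl]oxy}-6-ethenyl-3,6-dimethyl-7-(prop-1-en-2-yl)-3a,4,5,6,7,7a-hexahydro-1-benzofuran-2-olate (enolate of 20) | C=C[C@@]1(C)C[C@H](O[Si](C)(C)C(C)(C)C)[C@@H]2[C@@H](OC([O-])=C2C)[C@@H]1C(=C)C.[K+] | intermediate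
22 | (3S,3aS,4S,6R,7R,7aS)-4-{[tert-butyl(dimethyl)silyl]oxy}-6-ethenyl-3-hydroxy-3,6-dimethyl-7-(prop-1-en-2-yl)hexahydro-1-benzofuran-2(3H)-one | C=C[C@@]1(C)C[C@H](O[Si](C)(C)C(C)(C)C)[C@@H]2[C@@H](OC(=O)[C@@]2(C)O)[C@@H]1C(=C)C | intermediate
23 | angelic acid, (2Z)-2-methylbut-2-enoic acid | C/C=C(/C)C(=O)O | starting material
24 | (2Z)-2-methylbut-2-enoic 2,4,6-trichlorobenzoic anhydride | C/C=C(/C)C(=O)OC(=O)c1c(Cl)cc(Cl)cc1Cl | intermediate
25 | (3S,3aS,4S,6R,7R,7aS)-4-{[tert-butyl(dimethyl)silyl]oxy}-6-ethenyl-3,6-dimethyl-2-oxo-7-(prop-1-en-2-yl)octahydro-1-benzofuran-3-yl (2Z)-2-methylbut-2-enoate | C=C[C@@]1(C)C[C@H](O[Si](C)(C)C(C)(C)C)[C@@H]2[C@@H](OC(=O)[C@@]2(C)OC(=O)/C(C)=C\C)[C@@H]1C(=C)C | intermediate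
26 | (3S,3aR,4S,6R,7R,7aS)-6-ethenyl-4-hydroxy-3,6-dimethyl-2-oxo-7-(prop-1-en-2-yl)octahydro-1-benzofuran-3-yl (2Z)-2-methylbut-2-enoate | C=C[C@@]1(C)C[C@H](O)[C@@H]2[C@@H](OC(=O)[C@@]2(C)OC(=O)/C(C)=C\C)[C@@H]1C(=C)C | intermediate
27 | (3S,3aR,4S,6R,7R,7aS)-4-acetoxy-6-ethenyl-3,6-dimethyl-2-oxo-7-(prop-1-en-2-yl)octahydro-1-benzofuran-3-yl (2Z)-2-methylbut-2-enoate (CNP0140071.1) | C=C[C@@]1(C)C[C@H](OC(C)=O)[C@@H]2[C@@H](OC(=O)[C@@]2(C)OC(=O)/C(C)=C\C)[C@@H]1C(=C)C | target

## Step count and least certain steps

Total: 17 steps. Longest linear sequence: 17 steps, from 1 and 2 to 27; 5 and 23 are bought and enter at steps 3 and 15.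

**Step 8 (key step).**
- *What may go wrong.* Hydride shift from C1 (giving the seven-membered ketone) or proton loss to an allylic alcohol may compete with the ring-bond shift. In a fused epoxide the C1–H bond is often as well aligned with the breaking C10–O bond as the ring bond is, and the cation is flanked by π bonds. A Lewis-acid-induced ene closure of the product aldehyde on the isopropenyl group is a further risk on warming.
- *Fallback.* It sets out from 11 and returns at 13. It keeps the same C9 shift but enforces it through a halohydrin. NBS in aqueous THF should form the bromonium ion anti to isopropenyl and admit water at the tertiary carbon, giving (1S,2S,3R,7S)-7-bromo-3-{[tert-butyl(dimethyl)silyl]oxy}-1-methyl-2-(prop-1-en-2-yl)cyclohept-4-en-1-ol F1. K2CO3 in methanol closes it to tert-butyl(dimethyl){[(1S,2S,3R,7R)-1-methyl-2-(prop-1-en-2-yl)-8-oxabicyclo[5.1.0]oct-4-en-3-yl]oxy}silane F2, the epoxide with oxygen syn to isopropenyl. LiBr with HMPA in hot toluene opens F2 at C10 with inversion to the bromohydrin salt, and loss of bromide with anti migration of the ring bond gives 13. The double inversion from F2 equals the single inversion from 12. If the peracid of step 7 should prefer the other face, the epoxide it forms is F2 itself and the same halide-mediated contraction applies.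

**Step 3.**
- *What may go wrong.* Enantioface selection may erode with a sterically small alkynyl aldehyde, and traces of base may isomerise the skipped enynal before it is captured.
- *Fallback.* It sets out from 4 and 6 and returns at 8. It moves the stereocontrol from C–C bond formation to a ketone reduction. Quenching 6 with 2-isopropoxy-4,4,5,5-tetramethyl-1,3,2-dioxaborolane gives the neutral, isolable 2-(2,4-dimethylpenta-2,4-dien-1-yl)-4,4,5,5-tetramethyl-1,3,2-dioxaborolane F3. Uncatalysed γ-allylboration of 4 gives racemic 2-methyl-3-(prop-1-en-2-yl)nona-1,8-dien-5-yn-4-ol F4. Dess–Martin oxidation gives 2-methyl-3-(prop-1-en-2-yl)nona-1,8-dien-5-yn-4-one F5. Corey–Bakshi–Shibata reduction ((S)-2-methyl-CBS-oxazaborolidine, catecholborane, −78 °C), with the alkynyl group acting as the small substituent, should give 8.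

**Step 6.**
- *What may go wrong.* Discrimination between the two diastereotopic isopropenyl groups may be poor, and closure onto a 1,1-disubstituted alkene is slow enough for oligomerisation or double-bond migration in the skipped diene.
- *Fallback.* It sets out from 9 and returns at 11. The order of silylation and metathesis is reversed, so the free hydroxyl, not a silyl ether, biases the closure, and the diastereomers are separated as alcohols. Metathesis of 9 with the same catalyst gives (1R,7R)-6-methyl-7-(prop-1-en-2-yl)cyclohepta-2,5-dien-1-ol F6, which is silylated with TBSOTf and 2,6-lutidine to 11.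

**Step 11.**
- *What may go wrong.* The C11 radical may be captured by O2, or reduced by the stannane, before it cyclises, because the rates are of the same order at air saturation. Oxygen may also add at C8 with poor facial selectivity.
- *Fallback.* It sets out from 16 and returns at 18 with no new isolated compound. The tin hydride chain is replaced by a cobalt-mediated reductive cyclisation under air: Co(salen) (divalent cobalt, catalytic), NaBH4, NaOH, ethanol, 40 °C. The radical is released from an alkylcobalt species at low stationary concentration, and the cyclised radical is taken up as a cobalt peroxide that borohydride reduces to the alcohol.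

**Step 15.**
- *What may go wrong.* Acylation of the tertiary, electron-poor hydroxyl may be incomplete, and the Z double bond may isomerise to the tiglate under the heat and nucleophilic catalysis needed to force it.
- *Fallback.* It sets out from 22 and returns at 25. The Z alkene is built after the ester bond, so forcing acylation conditions cannot harm it. 22 is acylated with 2-[bis(2,2,2-trifluoroethoxy)phosphoryl]propanoyl chloride (pyridine, DMAP) to (3S,3aS,4S,6R,7R,7aS)-4-{[tert-butyl(dimethyl)silyl]oxy}-6-ethenyl-3,6-dimethyl-2-oxo-7-(prop-1-en-2-yl)octahydro-1-benzofuran-3-yl 2-[bis(2,2,2-trifluoroethoxy)phosphoryl]propanoate F7. Still–Gennari olefination with acetaldehyde (KN(SiMe3)2, 18-crown-6, THF, −78 °C) should give the Z-configured 25.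

## Further compounds

F1 | step 8 | (1S,2S,3R,7S)-7-bromo-3-{[tert-butyl(dimethyl)silyl]oxy}-1-methyl-2-(prop-1-en-2-yl)cyclohept-4-en-1-ol | C[C@@]1(O)[C@@H](Br)CC=C[C@@H](O[Si](C)(C)C(C)(C)C)[C@@H]1C(=C)C
F2 | step 8 | tert-butyl(dimethyl){[(1S,2S,3R,7R)-1-methyl-2-(prop-1-en-2-yl)-8-oxabicyclo[5.1.0]oct-4-en-3-yl]oxy}silane | C[C@@]12O[C@@H]1CC=C[C@@H](O[Si](C)(C)C(C)(C)C)[C@@H]2C(=C)C
F3 | step 3 | 2-(2,4-dimethylpenta-2,4-dien-1-yl)-4,4,5,5-tetramethyl-1,3,2-dioxaborolane | C=C(C)C=C(C)CB1OC(C)(C)C(C)(C)O1
F4 | step 3 | racemic 2-methyl-3-(prop-1-en-2-yl)nona-1,8-dien-5-yn-4-ol | C=CCC#CC(O)C(C(C)=C)C(C)=C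
F5 | step 3 | 2-methyl-3-(prop-1-en-2-yl)nona-1,8-dien-5-yn-4-one | C=CCC#CC(=O)C(C(C)=C)C(C)=C
F6 | step 6 | (1R,7R)-6-methyl-7-(prop-1-en-2-yl)cyclohepta-2,5-dien-1-ol | CC1=CCC=C[C@@H](O)[C@@H]1C(=C)C
F0 | step 11 | none | none
F7 | step 15 | (3S,3aS,4S,6R,7R,7aS)-4-{[tert-butyl(dimethyl)silyl]oxy}-6-ethenyl-3,6-dimethyl-2-oxo-7-(prop-1-en-2-yl)octahydro-1-benzofuran-3-yl 2-[bis(2,2,2-trifluoroethoxy)phosphoryl]propanoate | C=C[C@@]1(C)C[C@H](O[Si](C)(C)C(C)(C)C)[C@@H]2[C@@H](OC(=O)[C@@]2(C)OC(=O)C(C)P(=O)(OCC(F)(F)F)OCC(F)(F)F)[C@@H]1C(=C)C
A1 | alternative 1 | Se-phenyl (3R)-3-{[ethenyl(dimethyl)silyl]oxy}-5-methyl-4-(prop-1-en-2-yl)hex-5-eneselenoate | C=C[Si](C)(C)O[C@H](CC(=O)[Se]c1ccccc1)C(C(C)=C)C(C)=C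
A2 | alternative 1 | (3R,4R,5R)-3-ethenyl-5-hydroxy-3-methyl-4-(prop-1-en-2-yl)cyclohexan-1-one | C=C[C@@]1(C)CC(=O)C[C@@H](O)[C@@H]1C(=C)C
A3 | alternative 2 | (3R,4R,5R)-3-(2-bromo-1-ethoxypropoxy)-5-ethenyl-5-methyl-4-(prop-1-en-2-yl)cyclohex-1-ene | C=C[C@@]1(C)CC=C[C@@H](OC(OCC)C(C)Br)[C@@H]1C(=C)C
A4 | alternative 2 | (3aR,4S,6R,7R,7aS)-2-ethoxy-6-ethenyl-3,6-dimethyl-7-(prop-1-en-2-yl)octahydro-1-benzofuran-4-ol | C=C[C@@]1(C)C[C@H](O)[C@@H]2[C@@H](OC(OCC)C2C)[C@@H]1C(=C)C
A5 | alternative 3 | methyl (2Z,4S,6R,7R)-2-(bromomethyl)-4-{[tert-butyl(dimethyl)silyl]oxy}-6-ethenyl-7-formyl-6,8-dimethylnona-2,8-dienoate | O=C[C@H](C(=C)C)[C@@](C)(C=C)C[C@H](O[Si](C)(C)C(C)(C)C)/C=C(\CBr)C(=O)OC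
A6 | alternative 3 | (3aS,4S,6R,7R,7aS)-4-{[tert-butyl(dimethyl)silyl]oxy}-6-ethenyl-6-methyl-3-methylidene-7-(prop-1-en-2-yl)hexahydro-1-benzofuran-2(3H)-one | C=C[C@@]1(C)C[C@H](O[Si](C)(C)C(C)(C)C)[C@@H]2[C@@H](OC(=O)C2=C)[C@@H]1C(=C)C
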